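Ring B is assembled last on a preformed, enantioenriched ring A (eudesmane numbering). The disconnection removes the C7–C8 ethano unit (methyl vinyl ketone, whose acetyl group is the masked acrylic acid) from between C9, the neopentyl carbon on the quaternary C10, and C6, the exocyclic carbon on C5 that a C4 ketone turns into a Michael acceptor. In one pot, a deoxygenative radical conjugate addition joins C9 to C8; base then unmasks the C5=C6 enone and the new ketone enolate closes C6–C7, setting C7 and C5 against C10. The precursor is (3S)-3-(hydroxymethyl)-2-(methoxymethyl)-3-methylcyclohexanone; the C4 ketone later delivers C15 and the C3=C4 alkene.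

Key step: step 6

Remark: atom labels follow eudesmane numbering (C10 quaternary carbon with methyl C14; C5 ring-fusion CH; C4 ring carbon bearing C15H2–O; C7 carbon bearing the acrylic acid C11(=C13)–C12). 5,7-Di-tert-butyl-3-phenylbenzoxazolium tetrafluoroborate and [bis(2,2,2-trifluoroethoxy)phosphoryl]acetic acid are taken as purchasable reagents.

Step 1
Reactants: 1 3-methoxybenzyl alcohol
Product: 2 3-(hydroxymethyl)cyclohex-2-en-1-one
Conditions: Li, NH3(l)/THF, t-BuOH, −78 to −33 °C; then 2 M HCl, THF, rt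
Reagents that add atoms: water, O
Why: Birch reduction of the anisole (as its lithium alkoxide, which resists benzylic hydrogenolysis) gives the 1-methoxy-1,4-diene, and acid hydrolysis of the enol ether with conjugation gives the enone; no stereocenter is formed.

Step 2
Reactants: 2 3-(hydroxymethyl)cyclohex-2-en-1-one
Product: 3 3-{[(tert-butyldimethylsilyl)oxy]methyl}cyclohex-2-en-1-one
Conditions: TBSCl, imidazole, DMF, rt
Reagents that add atoms: tert-butyldimethylsilyl chloride, CC(C)(C)[Si](C)(C)Cl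
Why: Standard silylation of the primary alcohol protects the future C9 oxygen from the organoaluminium reagent.

Step 3
Reactants: 3 3-{[(tert-butyldimethylsilyl)oxy]methyl}cyclohex-2-en-1-one
Product: 4 tert-butyldimethyl{[(1S)-1-methyl-3-[(trimethylsilyl)oxy]cyclohex-2-en-1-yl]methoxy}silane
Conditions: Me3Al (1.5 equiv), Cu(O2CC4H3S) (copper thiophene-2-carboxylate, 3 mol%), chiral phosphoramidite L* (2,2'-biphenol/bis(1-phenylethyl)amine type, 6 mol%; enantiomer that gives (S)-4), Et2O, −30 °C; then TMSOTf, THF, 0 °C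
Reagents that add atoms: trimethylaluminium, C[Al](C)C; trimethylsilyl trifluoromethanesulfonate, C[Si](C)(C)OS(=O)(=O)C(F)(F)F
Why: Copper-catalysed asymmetric conjugate addition of methyl to the β-substituted cyclohexenone should create the quaternary C10 under ligand control of the enone face, and O-silylation of the aluminium enolate fixes the enolate toward C5.

Step 4
Reactants: 4 tert-butyldimethyl{[(1S)-1-methyl-3-[(trimethylsilyl)oxy]cyclohex-2-en-1-yl]methoxy}silane
Product: 5 (3S)-3-{[(tert-butyldimethylsilyl)oxy]methyl}-2-(methoxymethyl)-3-methylcyclohexan-1-one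
Conditions: MeOCH2Cl, ZnBr2 (10 mol%), CH2Cl2, 0 °C
Reagents that add atoms: chloromethyl methyl ether, COCCl
Why: Lewis-acid-catalysed alkylation of the silyl enol ether with the α-chloro ether (Mukaiyama-type alkylation) places C6 on C5 only, as a β-methoxy ketone that masks the later enone; the C5 epimer mixture is erased in step 6.

Step 5
Reactants: 5 (3S)-3-{[(tert-butyldimethylsilyl)oxy]methyl}-2-(methoxymethyl)-3-methylcyclohexan-1-one
Product: 6 (3S)-3-(hydroxymethyl)-2-(methoxymethyl)-3-methylcyclohexan-1-one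
Conditions: HF·pyridine, THF, 0 °C to rt
Reagents that add atoms: none
Why: Fluoride cleavage of the silyl ether frees the C9 hydroxyl under conditions that should leave the β-methoxy ketone intact.

Step 6
Reactants: 6 (3S)-3-(hydroxymethyl)-2-(methoxymethyl)-3-methylcyclohexan-1-one; 7 methyl vinyl ketone
Product: 10 (4aR,7R,8aR)-7-acetyl-4a-methyloctahydronaphthalen-1(2H)-one, via keto ether 8 (not isolated), via enone 9 (not isolated)
Conditions: 5,7-di-tert-butyl-3-phenylbenzoxazolium tetrafluoroborate, pyridine, MTBE, rt; then 7 (4 equiv), [Ir(ppy)2(dtbbpy)]PF6 (1 mol%), DMSO, blue LED, rt; then excess 7 evaporated, KOt-Bu (1.3 equiv), t-BuOH/THF, 0 °C, quenched once 8 is consumed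
Reagents that add atoms: none
Why: The alcohol condenses with the benzoxazolium salt; photo-oxidation of the adduct and β-scission release the neopentyl C9 radical, which adds to the CH2 terminus of 7 (Giese addition, forms C8–C9), and the α-keto radical is reduced and protonated to 8. Base then eliminates methanol (E1cB) to the exo-methylene ketone 9, and the methyl ketone enolate adds through C7 to C6 (intramolecular Michael addition, forms C6–C7); the sequence is a one-pot radical conjugate addition/Michael annulation related to Robinson-type annulations of masked vinyl ketones. Ring B closes in a 6-endo-trig (enolexo) mode through a chair in which the C10 methyl is axial. C7 is set by the equatorial preference of the acetyl group in that chair (it is α to a ketone and can still equilibrate to the equatorial epimer), and C5 by axial protonation of the ring A enolate on the face opposite the C10 methyl, which gives the trans-decalin. The step needs intermolecular capture of the C9 radical without rearrangement; keeping the enone masked as the β-methoxy ketone during the radical stage excludes the 1,2-vinyl shift and self-addition, and excess 7 secures capture.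

Step 7
Reactants: 10 (4aR,7R,8aR)-7-acetyl-4a-methyloctahydronaphthalen-1(2H)-one
Product: 11 1-[(2R,4aR,8aR)-4a-methyl-8-{[(trifluoromethyl)sulfonyl]oxy}-1,2,3,4,4a,5,6,8a-octahydronaphthalen-2-yl]ethenyl trifluoromethanesulfonate
Conditions: KN(SiMe3)2 (2.3 equiv), THF, −78 °C; then PhNTf2 (2.4 equiv), −78 to 0 °C; NH4Cl work-up
Reagents that add atoms: N-phenylbis(trifluoromethanesulfonimide), O=S(=O)(N(c1ccccc1)S(=O)(=O)C(F)(F)F)C(F)(F)F
Why: Kinetic deprotonation at the less substituted α-carbons (C3H2 rather than the C5 methine, C13H3 rather than the C7 methine) and O-triflation should give the C3=C4 and C11=C13 enol triflates without touching C5 or C7.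

Step 8
Reactants: 11 1-[(2R,4aR,8aR)-4a-methyl-8-{[(trifluoromethyl)sulfonyl]oxy}-1,2,3,4,4a,5,6,8a-octahydronaphthalen-2-yl]ethenyl trifluoromethanesulfonate
Product: 12 2-(trimethylsilyl)ethyl 2-[(2R,4aS,8aR)-4a-methyl-8-{[(trifluoromethyl)sulfonyl]oxy}-1,2,3,4,4a,5,6,8a-octahydronaphthalen-2-yl]prop-2-enoate
Conditions: Pd(OAc)2 (5 mol%), PPh3 (10 mol%), CO (1 atm), Me3SiCH2CH2OH (3 equiv), Et3N, DMF, rt, stopped at mono-conversion
Reagents that add atoms: carbon monoxide, [C-]#[O+]; 2-(trimethylsilyl)ethanol, C[Si](C)(C)CCO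
Why: Palladium-catalysed alkoxycarbonylation of a vinyl triflate; the unhindered 1,1-disubstituted acyclic triflate should undergo oxidative addition faster than the ring triflate flanked by the C5 ring-fusion carbon, giving the C12 ester only.

Step 9
Reactants: 12 2-(trimethylsilyl)ethyl 2-[(2R,4aS,8aR)-4a-methyl-8-{[(trifluoromethyl)sulfonyl]oxy}-1,2,3,4,4a,5,6,8a-octahydronaphthalen-2-yl]prop-2-enoate
Product: 13 2-(trimethylsilyl)ethyl 2-[(2R,4aR,8aR)-8-(hydroxymethyl)-4a-methyl-1,2,3,4,4a,5,6,8a-octahydronaphthalen-2-yl]prop-2-enoate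
Conditions: Bu3SnCH2OH, Pd(PPh3)4 (5 mol%), LiCl, 1,4-dioxane, 95 °C
Reagents that add atoms: (tributylstannyl)methanol, CCCC[Sn](CCCC)(CCCC)CO
Why: Stille coupling of the remaining vinyl triflate with the hydroxymethylstannane installs C15 as the primary allylic alcohol with the C3=C4 alkene already in place.

Step 10
Reactants: 13 2-(trimethylsilyl)ethyl 2-[(2R,4aR,8aR)-8-(hydroxymethyl)-4a-methyl-1,2,3,4,4a,5,6,8a-octahydronaphthalen-2-yl]prop-2-enoate; 14 [bis(2,2,2-trifluoroethoxy)phosphoryl]acetic acid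
Product: 15 2-(trimethylsilyl)ethyl 2-[(2R,4aR,8aR)-8-[({[bis(2,2,2-trifluoroethoxy)phosphoryl]acetyl}oxy)methyl]-4a-methyl-1,2,3,4,4a,5,6,8a-octahydronaphthalen-2-yl]prop-2-enoate
Conditions: DCC, DMAP (cat.), CH2Cl2, 0 °C to rt
Reagents that add atoms: none
Why: Steglich esterification of the unhindered primary allylic alcohol; the acrylate ester is inert.

Step 11
Reactants: 15 2-(trimethylsilyl)ethyl 2-[(2R,4aR,8aR)-8-[({[bis(2,2,2-trifluoroethoxy)phosphoryl]acetyl}oxy)methyl]-4a-methyl-1,2,3,4,4a,5,6,8a-octahydronaphthalen-2-yl]prop-2-enoate; 16 4-[(tert-butyldimethylsilyl)oxy]benzaldehyde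
Product: 17 2-(trimethylsilyl)ethyl 2-[(2R,4aR,8aR)-8-{[((2Z)-3-{4-[(tert-butyldimethylsilyl)oxy]phenyl}prop-2-enoyl)oxy]methyl}-4a-methyl-1,2,3,4,4a,5,6,8a-octahydronaphthalen-2-yl]prop-2-enoate
Conditions: KN(SiMe3)2, 18-crown-6, THF, −78 °C; then 16, −78 °C
Reagents that add atoms: none
Why: Still–Gennari modification of the Horner–Wadsworth–Emmons olefination; fast, irreversible elimination from the trifluoroethyl phosphonate adduct under dissociating conditions should give the Z-cinnamate.

Step 12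
Reactants: 17 2-(trimethylsilyl)ethyl 2-[(2R,4aR,8aR)-8-{[((2Z)-3-{4-[(tert-butyldimethylsilyl)oxy]phenyl}prop-2-enoyl)oxy]methyl}-4a-methyl-1,2,3,4,4a,5,6,8a-octahydronaphthalen-2-yl]prop-2-enoate
Product: 18 2-[(2R,4aR,8aR)-8-({[(2Z)-3-(4-hydroxyphenyl)prop-2-enoyl]oxy}methyl)-4a-methyl-1,2,3,4,4a,5,6,8a-octahydronaphthalen-2-yl]prop-2-enoic acid
Conditions: Bu4NF (3 equiv), THF, 0 °C, dark; dilute HCl work-up
Reagents that add atoms: none
Why: Fluoride cleaves the aryl silyl ether and fragments the 2-(trimethylsilyl)ethyl ester in one operation, under conditions mild enough that the Z-alkene and the allylic ester should survive.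

Compound list
1 | 3-methoxybenzyl alcohol | COc1cccc(CO)c1 | starting material
2 | 3-(hydroxymethyl)cyclohex-2-en-1-one | O=C1C=C(CO)CCC1 | intermediate
3 | 3-{[(tert-butyldimethylsilyl)oxy]methyl}cyclohex-2-en-1-one | O=C1C=C(CO[Si](C)(C)C(C)(C)C)CCC1 | intermediate
4 | tert-butyldimethyl{[(1S)-1-methyl-3-[(trimethylsilyl)oxy]cyclohex-2-en-1-yl]methoxy}silane | C[C@]1(CO[Si](C)(C)C(C)(C)C)CCCC(O[Si](C)(C)C)=C1 | intermediate
5 | (3S)-3-{[(tert-butyldimethylsilyl)oxy]methyl}-2-(methoxymethyl)-3-methylcyclohexan-1-one (C2 epimers) | COCC1C(=O)CCC[C@]1(C)CO[Si](C)(C)C(C)(C)C | intermediate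
6 | (3S)-3-(hydroxymethyl)-2-(methoxymethyl)-3-methylcyclohexan-1-one (C2 epimers) | COCC1C(=O)CCC[C@]1(C)CO | intermediate
7 | methyl vinyl ketone (but-3-en-2-one) | C=CC(C)=O | starting material
8 | (3S)-2-(methoxymethyl)-3-methyl-3-(4-oxopentyl)cyclohexan-1-one (keto ether, C2 epimers) | COCC1C(=O)CCC[C@]1(C)CCCC(C)=O | intermediate
9 | (3S)-3-methyl-2-methylidene-3-(4-oxopentyl)cyclohexan-1-one (enone) | C=C1C(=O)CCC[C@]1(C)CCCC(C)=O | intermediate
10 | (4aR,7R,8aR)-7-acetyl-4a-methyloctahydronaphthalen-1(2H)-one | CC(=O)[C@@H]1CC[C@@]2(C)CCCC(=O)[C@@H]2C1 | intermediate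
11 | 1-[(2R,4aR,8aR)-4a-methyl-8-{[(trifluoromethyl)sulfonyl]oxy}-1,2,3,4,4a,5,6,8a-octahydronaphthalen-2-yl]ethenyl trifluoromethanesulfonate | C=C(OS(=O)(=O)C(F)(F)F)[C@@H]1CC[C@@]2(C)CCC=C(OS(=O)(=O)C(F)(F)F)[C@@H]2C1 | intermediate
12 | 2-(trimethylsilyl)ethyl 2-[(2R,4aS,8aR)-4a-methyl-8-{[(trifluoromethyl)sulfonyl]oxy}-1,2,3,4,4a,5,6,8a-octahydronaphthalen-2-yl]prop-2-enoate | C=C(C(=O)OCC[Si](C)(C)C)[C@@H]1CC[C@@]2(C)CCC=C(OS(=O)(=O)C(F)(F)F)[C@@H]2C1 | intermediate
13 | 2-(trimethylsilyl)ethyl 2-[(2R,4aR,8aR)-8-(hydroxymethyl)-4a-methyl-1,2,3,4,4a,5,6,8a-octahydronaphthalen-2-yl]prop-2-enoate | C=C(C(=O)OCC[Si](C)(C)C)[C@@H]1CC[C@@]2(C)CCC=C(CO)[C@@H]2C1 | intermediate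
14 | [bis(2,2,2-trifluoroethoxy)phosphoryl]acetic acid | OC(=O)CP(=O)(OCC(F)(F)F)OCC(F)(F)F | starting material
15 | 2-(trimethylsilyl)ethyl 2-[(2R,4aR,8aR)-8-[({[bis(2,2,2-trifluoroethoxy)phosphoryl]acetyl}oxy)methyl]-4a-methyl-1,2,3,4,4a,5,6,8a-octahydronaphthalen-2-yl]prop-2-enoate | C=C(C(=O)OCC[Si](C)(C)C)[C@@H]1CC[C@@]2(C)CCC=C(COC(=O)CP(=O)(OCC(F)(F)F)OCC(F)(F)F)[C@@H]2C1 | intermediate
16 | 4-[(tert-butyldimethylsilyl)oxy]benzaldehyde | O=Cc1ccc(O[Si](C)(C)C(C)(C)C)cc1 | starting material
17 | 2-(trimethylsilyl)ethyl 2-[(2R,4aR,8aR)-8-{[((2Z)-3-{4-[(tert-butyldimethylsilyl)oxy]phenyl}prop-2-enoyl)oxy]methyl}-4a-methyl-1,2,3,4,4a,5,6,8a-octahydronaphthalen-2-yl]prop-2-enoate | C=C(C(=O)OCC[Si](C)(C)C)[C@@H]1CC[C@@]2(C)CCC=C(COC(=O)/C=C\c3ccc(O[Si](C)(C)C(C)(C)C)cc3)[C@@H]2C1 | intermediate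
18 | 2-[(2R,4aR,8aR)-8-({[(2Z)-3-(4-hydroxyphenyl)prop-2-enoyl]oxy}methyl)-4a-methyl-1,2,3,4,4a,5,6,8a-octahydronaphthalen-2-yl]prop-2-enoic acid | C=C(C(=O)O)[C@@H]1CC[C@@]2(C)CCC=C(COC(=O)/C=C\c3ccc(O)cc3)[C@@H]2C1 | target

Total step count: 12. Longest linear sequence: 12 steps (1 to 18).

Steps most likely to fail

Step 6. The C9 radical may be quenched by hydrogen-atom transfer or over-reduced before it is captured by 7. The base stage may also equilibrate C5 toward the cis-fused ring system or divert material into aldol products. Fallback: from 6, an Appel iodination (I2, PPh3, imidazole, toluene, 80 °C) should give (3S)-3-(iodomethyl)-2-(methoxymethyl)-3-methylcyclohexan-1-one F1. A silane-mediated radical chain (tris(trimethylsilyl)silane, AIBN, 7, benzene, 80 °C) then delivers the keto ether 8 as an isolated compound. It is cyclised in a separate operation with catalytic KOt-Bu, so the route is rejoined at 8 and the two bond formations can be optimised apart.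

Step 8. Site selectivity between the two vinyl triflates may be lost, with carbonylation of both or of the ring triflate. Fallback: from 6, the annulation of step 6 is run with prop-2-enal in place of 7 to give (2R,4aR,8aR)-4a-methyl-8-oxodecahydronaphthalene-2-carbaldehyde F2, in which the two carbonyl groups differ in kind. Ohira–Bestmann homologation (dimethyl (1-diazo-2-oxopropyl)phosphonate, K2CO3, MeOH) gives (4aR,7R,8aR)-7-ethynyl-4a-methyloctahydronaphthalen-1(2H)-one F3. Branch-selective alkoxycarbonylation of the terminal alkyne (Pd(OAc)2, 2-pyridyldiphenylphosphine, MeSO3H, CO, 2-(trimethylsilyl)ethanol) gives 2-(trimethylsilyl)ethyl 2-[(2R,4aR,8aR)-4a-methyl-8-oxodecahydronaphthalen-2-yl]prop-2-enoate F4. Kinetic enol triflation of its only ketone (KN(SiMe3)2, PhNTf2, −78 °C) returns to the route at 12.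

Step 3. Facial selectivity of methyl transfer to the β-carbon bearing the silyloxymethyl group may be insufficient, or incomplete O-silylation of the aluminium enolate may lose the regiodefined enol ether. Fallback: from 3, Corey–Bakshi–Shibata reduction (oxazaborolidine catalyst, BH3·SMe2) should give (1S)-3-{[(tert-butyldimethylsilyl)oxy]methyl}cyclohex-2-en-1-ol F5. Hydroxyl-directed Simmons–Smith cyclopropanation (Et2Zn, CH2I2) gives (1R,2S,6R)-6-{[(tert-butyldimethylsilyl)oxy]methyl}bicyclo[4.1.0]heptan-2-ol F6, and Dess–Martin oxidation gives (1R,6R)-6-{[(tert-butyldimethylsilyl)oxy]methyl}bicyclo[4.1.0]heptan-2-one F7. Dissolving-metal cleavage of the external cyclopropane bond next to the carbonyl (Li, NH3, t-BuOH; then TMSCl, Et3N) turns the cyclopropane CH2 into the C10 methyl and traps the C5 enolate, returning to the route at 4.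

Further compounds
F1 | step 6 | (3S)-3-(iodomethyl)-2-(methoxymethyl)-3-methylcyclohexan-1-one | COCC1C(=O)CCC[C@]1(C)CI
F2 | step 8 | (2R,4aR,8aR)-4a-methyl-8-oxodecahydronaphthalene-2-carbaldehyde | O=C[C@@H]1CC[C@@]2(C)CCCC(=O)[C@@H]2C1
F3 | step 8 | (4aR,7R,8aR)-7-ethynyl-4a-methyloctahydronaphthalen-1(2H)-one | C#C[C@@H]1CC[C@@]2(C)CCCC(=O)[C@@H]2C1
F4 | step 8 | 2-(trimethylsilyl)ethyl 2-[(2R,4aR,8aR)-4a-methyl-8-oxodecahydronaphthalen-2-yl]prop-2-enoate | C=C(C(=O)OCC[Si](C)(C)C)[C@@H]1CC[C@@]2(C)CCCC(=O)[C@@H]2C1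
F5 | step 3 | (1S)-3-{[(tert-butyldimethylsilyl)oxy]methyl}cyclohex-2-en-1-ol | O[C@H]1CCCC(CO[Si](C)(C)C(C)(C)C)=C1
F6 | step 3 | (1R,2S,6R)-6-{[(tert-butyldimethylsilyl)oxy]methyl}bicyclo[4.1.0]heptan-2-ol | O[C@H]1CCC[C@@]2(CO[Si](C)(C)C(C)(C)C)C[C@@H]12
F7 | step 3 | (1R,6R)-6-{[(tert-butyldimethylsilyl)oxy]methyl}bicyclo[4.1.0]heptan-2-one | O=C1CCC[C@@]2(CO[Si](C)(C)C(C)(C)C)C[C@@H]12
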